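Remark: the target has no stereocentre and is taken in its open keto acid form. Locants used below: ring carbons C1–C6 (C1 bears the carboxyl carbon C7, C2 the hydroxyl, C4 the methoxy group, C6 the chain) and chain carbons C1'–C13' counted from the benzylic position.

## Analysis of the target

The target 10 is a tetrasubstituted benzene. C1 bears the carboxyl group (C7), C2 a free hydroxyl, C4 a methoxy group and C6 a thirteen-carbon chain: benzylic C1', ketone C2', eleven methylene groups C3'–C13' and a terminal primary hydroxyl. There is no stereocentre, so the problem is one of regiochemistry and functional-group compatibility only. The sensitive parts are the electron-rich salicylic acid (protodecarboxylation in hot acid), the doubly activated C1' methylene, and the 1,5 relation between the carboxyl oxygen and the C2' ketone, which lets the keto acid close to an isocoumarin under dehydrating conditions. The difficulties are to place three different groups on the contiguous carbons C6, C1 and C2, to tell the two phenolic oxygens apart (free at C2, methylated at C4), and to attach a long functionalised chain at the crowded position C6. The plan rests on two facts. C6 is the only C–H ortho to the carboxyl group once C2 carries oxygen, and C1'–C2' with everything behind it is an acylmethyl group, which is exactly what a β-keto sulfoxonium ylide delivers as a metal carbene. The isocoumarin that threatens the target then becomes useful: it is the natural product of a carboxylate-directed acylmethylation, it masks acid and ketone together, and its carbonyl lies peri to the C2 oxygen, where it can direct a selective demethylation.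

## Retrosynthetic reasoning

**10 ⇒ 9.** No skeletal bond is cut first. The carboxyl oxygen on C7 is joined on paper to C2', which turns keto acid 10 into the enol lactone 9 (8-hydroxy-3-(11-hydroxyundecyl)-6-methoxyisochromen-1-one). This lactone is the trap the target is always close to, so it is better used than fought: it holds acid and ketone in one neutral ring that survives Lewis acids and chromatography. The forward reaction is an alkaline ring opening, made irreversible in base because the enolate released at C2' ketonises. Its one demand is a cold, short acidification so that 10 does not close again.

**9 ⇒ 8.** Two protecting groups are added: a methyl group on the oxygen that becomes the C2 hydroxyl and a benzyl group on the C13' oxygen, giving 8 (3-(11-benzyloxyundecyl)-6,8-dimethoxyisochromen-1-one). Methyl is chosen on the phenol because only in the lactone is this oxygen peri to a carbonyl group. A boron Lewis acid held in that six-membered chelate removes this methyl group and leaves the one on the C4 oxygen, so the two phenolic oxygens need not be differentiated at the outset. Benzyl is chosen on the chain because the same Lewis acid cleaves it, and because it is inert to the base used for the ylide and to the cationic rhodium catalyst.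

**8 ⇒ 5 + 6.** The isocoumarin is cut at the C6–C1' bond and at the lactone C–O bond. This leads through the open keto acid 7 to 2,4-dimethoxybenzoic acid 6 and the keto sulfoxonium ylide 5 (13-benzyloxy-1-(dimethyloxosulfuranylidene)tridecan-2-one). C6–C1' is the only bond joining ring and chain, and in 6 the carboxylate can reach no C–H other than C6, because C2 is blocked. Cutting C1'–C2' instead would need a benzylic carbanion beside an ester, and cutting C1–C7 would need a late carboxylation between two substituents. The gain is full convergence: 6 already holds C7 and both ring oxygens, and 5 holds the whole chain at the right oxidation level. The forward reaction must metalate C6–H under carboxylate direction, transfer the acylmethyl carbene from 5 with loss of its sulfoxide leaving group, and let the carboxyl oxygen close onto C2'.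

**5 ⇒ 2 + 3.** The ylide is cut at C1'–C2'. C1' with its sulfoxonium group comes from trimethylsulfoxonium iodide 3 by way of the methylide 4, and the acyl part C2'–C13' comes from ester 2 (benzyl 12-(benzyloxy)dodecanoate). The forward reaction is an acyl substitution on the ester by the ylide carbon. The product is a stabilised ylide that does not react further, so over-addition is not a concern.

**2 ⇒ 1.** Both benzyl–oxygen bonds of 2 are cut, which leads to 12-hydroxydodecanoic acid 1. This acid already contains the twelve chain carbons C2'–C13' and the terminal oxygen. One double O-benzylation protects the alcohol and turns the carboxyl group into an ester that can acylate 4.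

## Alternatives that were turned down

**Alternative 1:** Indanone tether, then oxidative cleavage.
- Disconnection: the C1–C7 bond, formed intramolecularly after C7 has been tied to C2'. The ring that closes is a five-membered carbocycle whose C7–C2' bond does not exist in the target and is cut later by oxidation.
- Forward key step: racemic 2-[11-(tert-butyldiphenylsilyloxy)undecyl]-3-(3,5-dimethoxyphenyl)propanoic acid A1, activated as a mixed anhydride, acylates its own ring ortho to the tether and gives racemic 2-[11-(tert-butyldiphenylsilyloxy)undecyl]-5,7-dimethoxyindan-1-one A2.
- For: the two ring positions flanking the tether are equivalent and doubly activated, so the closure is regiochemically unambiguous and needs no precious metal. On the reliability of the ring-forming event it is stronger than a C–H activation beside an ortho methoxy group.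
- Against: A1 needs three to four steps of its own (two alkylations, hydrolysis, decarboxylation). A2 contains a bond that must be destroyed, which takes α-oxygenation of the ketone and a glycol-type cleavage beside an easily oxidised dimethoxyarene. The stereocentre of A2 is made only to vanish. The selective demethylation and the unmasking of the chain still remain, so nothing is saved at the end.
- Comparison: about twice the step count, and linear. In place of the robust Friedel–Crafts closure, the chosen route offers one catalytic step that forms the only necessary ring–chain bond at the correct oxidation level and delivers acid and ketone already masked as lactone 8.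

**Alternative 2:** Cyclohexane-1,3-dione by Claisen closure, late aromatisation.
- Disconnection: the arene is built, not bought. The ring bond C3–C4 is closed by a Claisen condensation and the ring is aromatised afterwards.
- Forward key step: dimethyl 2-acetyl-3-[(2-(11-tert-butyldimethylsilyloxyundecyl)-1,3-dioxolan-2-yl)methyl]pentanedioate A3 (mixture of diastereomers) is treated with methoxide. The enolate of the acetyl methyl group attacks the distal ester and gives methyl 2,4-dioxo-6-[(2-(11-tert-butyldimethylsilyloxyundecyl)-1,3-dioxolan-2-yl)methyl]cyclohexane-1-carboxylate A4 (racemic).
- For: only enolate chemistry with cheap reagents. After aromatisation the C2 hydroxyl is hydrogen-bonded to the ester and the C4 hydroxyl is free, so methylation at C4 alone is easy. On differentiating the two oxygens it is stronger than the chosen route, which relies on a chelation-controlled demethylation.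
- Against: A3 must be assembled by conjugate addition to an unsaturated ester that already carries the ketal-masked C2' and the whole chain, which costs several steps. The Claisen closure competes with retro-Michael fragmentation. Dehydrogenating A4 is an oxidation-level correction that needs halogenating or quinone oxidants beside a ketal and a silyl ether. The ester that emerges sits between two ortho substituents and is hard to saponify, and the ketal needs acid. Hot base and acid are what a 2,4-dioxygenated benzoic acid with a 2-oxoalkyl neighbour tolerates worst.
- Comparison: ten steps or more against five, with stereocentres formed and discarded. The chosen route buys the ring with C7 and both oxygens in place as 6 and spends its only real risk on one bond.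

**Alternative 3:** Biomimetic aldol aromatisation of a diketo-dioxinone.
- Disconnection: the ring bond C1–C6, closed by intramolecular aldol condensation of a polyketide-like chain whose carboxyl end is masked as a dioxinone.
- Forward key step: 2,2-dimethyl-6-{2,4-dioxo-5-[2-(11-tert-butyldimethylsilyloxyundecyl)-1,3-dioxolan-2-yl]pentyl}-1,3-dioxin-4-one A5 is treated with a tertiary amine. The nucleophilic α-carbon of the dioxinone adds to the terminal ketone, and dehydration and enolisation give 7-hydroxy-2,2-dimethyl-5-[(2-(11-tert-butyldimethylsilyloxyundecyl)-1,3-dioxolan-2-yl)methyl]benzo[d][1,3]dioxin-4-one A6.
- For: very mild conditions. In A6 the C2 oxygen and C7 are locked together in the dioxinone ring while the C4 hydroxyl is free, so its methylation needs no selectivity. On this point it is again stronger than the chosen route. Hydroxide opening of the benzodioxinone resembles the last step of the chosen route.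
- Against: A5 is a labile polycarbonyl compound. Reaching it needs a two-carbon homologation and ketalisation of the C12 chain, activation, and C-acylation of a dioxinone-derived dianion, which is four to five steps of delicate enolate chemistry. O-cyclisation to a pyranone and thermal cycloreversion of the dioxinone to an acylketene compete. Three protecting groups are carried instead of two.
- Comparison: about nine to ten steps. It sets the oxygen pattern elegantly, but the benzene ring it builds can be bought as 6, and the chosen route replaces the whole polycarbonyl assembly by one C–H functionalisation.

Key step: step 3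

## Route

Step 1
Reactants: 1 12-hydroxydodecanoic acid
Product: 2 benzyl 12-(benzyloxy)dodecanoate
Conditions: NaH (2.5 equiv), BnBr (2.5 equiv), n-Bu4NI (cat.), DMF, 0 °C → rt
Reagents that add atoms: benzyl bromide, BrCc1ccccc1
Why: Double Williamson-type O-alkylation: NaH forms the carboxylate and the alkoxide, and both displace bromide from benzyl bromide (SN2, iodide catalysis). One operation protects the alcohol and turns the acid into an ester acyl donor.

Step 2
Reactants: 2 benzyl 12-(benzyloxy)dodecanoate; 3 trimethylsulfoxonium iodide
Product: 5 13-benzyloxy-1-(dimethyloxosulfuranylidene)tridecan-2-one, via dimethylsulfoxonium methylide 4 (not isolated)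
Conditions: 3 (3 equiv), KOtBu (3 equiv), THF, reflux, 2 h; then 2, THF, 0 °C → reflux
Reagents that add atoms: none
Why: Corey–Chaykovsky methylide formation, then acylation of the ylide carbon by the ester (addition–elimination with loss of benzyl oxide). The acidic β-keto sulfoxonium salt is deprotonated at once to the stabilised ylide 5, which does not add a second time, and the benzyl ether is inert to the base.

Step 3
Reactants: 5 13-benzyloxy-1-(dimethyloxosulfuranylidene)tridecan-2-one; 6 2,4-dimethoxybenzoic acid
Product: 8 3-(11-benzyloxyundecyl)-6,8-dimethoxyisochromen-1-one, via 2-(13-benzyloxy-2-oxotridecyl)-4,6-dimethoxybenzoic acid 7 (not isolated)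
Conditions: [Cp*RhCl2]2 (cat.), AgSbF6 (cat.), NaOAc (cat.), ClCH2CH2Cl, 100 °C, slow addition of 5
Reagents that add atoms: none
Why: AgSbF6 removes chloride from [Cp*RhCl2]2 to give a cationic Cp*Rh species of trivalent rhodium, which binds the carboxylate of 6 and cleaves the C6–H bond by acetate-assisted concerted metalation–deprotonation to a five-membered rhodacycle. The ylide carbon of 5 coordinates, dimethyl sulfoxide leaves to give a rhodium carbene, and 1,1-migratory insertion of the aryl group forms the C6–C1' bond. The rhodium alkyl so formed has no β-hydrogen, so protonation is its only outlet; it releases keto acid 7 and returns the catalyst without a change of oxidation state. Keto acid 7 then closes the lactone by 6-exo-trig attack of a carboxyl oxygen on the C2' ketone, and loss of water gives enol lactone 8. The closest known reaction type is the carboxylate-directed C–H acylmethylation and annulation of benzoic acids with sulfoxonium ylides to 3-substituted isocoumarins under trivalent rhodium or divalent ruthenium catalysis. No stereocentre is formed. The step needs site selectivity, which the substrate secures because the methoxy group blocks C2 and leaves C6 as the only position the carboxylate can reach, which also rules out a second insertion. It also needs chemoselectivity for C–H over O–H insertion, which is helped by the acetate buffer and by adding 5 slowly so that its standing concentration stays low.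

Step 4
Reactants: 8 3-(11-benzyloxyundecyl)-6,8-dimethoxyisochromen-1-one
Product: 9 8-hydroxy-3-(11-hydroxyundecyl)-6-methoxyisochromen-1-one
Conditions: BCl3 (4 equiv), C6HMe5 (3 equiv), CH2Cl2, −78 → 0 °C; then H2O
Reagents that add atoms: none
Why: Lewis-acid ether cleavage: boron binds the lactone carbonyl and the peri methoxy oxygen in a six-membered chelate and chloride removes that methyl group by SN2, while the unchelated C6 methoxy group stays. The benzyl ether is cleaved by O-coordination and benzyl transfer to pentamethylbenzene (Friedel–Crafts trapping), which keeps the benzyl cation off the electron-rich ring. The enol lactone is stable to the anhydrous acid.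

Step 5
Reactants: 9 8-hydroxy-3-(11-hydroxyundecyl)-6-methoxyisochromen-1-one
Product: 10 2-hydroxy-6-(13-hydroxy-2-oxotridecyl)-4-methoxybenzoic acid
Conditions: KOH (aq., 2 M), EtOH, N2, 60 °C; then 1 M HCl to pH 3, 0 °C, EtOAc
Reagents that add atoms: water, O (delivered as hydroxide from KOH, [K+].[OH-])
Why: Saponification of an enol lactone: hydroxide adds to the lactone carbonyl C7, the ring opens to carboxylate and enolate, and ketonisation of the enolate makes the opening irreversible in base. Cold, brief acidification then frees the keto acid before it can lactonise or decarboxylate.

## Compound list

1 | 12-hydroxydodecanoic acid | OCCCCCCCCCCCC(=O)O | starting material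
2 | benzyl 12-(benzyloxy)dodecanoate | O=C(OCc1ccccc1)CCCCCCCCCCCOCc1ccccc1 | intermediate
3 | trimethylsulfoxonium iodide | C[S+](C)(C)=O.[I-] | starting material
4 | dimethylsulfoxonium methylide | C=S(C)(C)=O | intermediate
5 | 13-benzyloxy-1-(dimethyloxosulfuranylidene)tridecan-2-one | CS(C)(=O)=CC(=O)CCCCCCCCCCCOCc1ccccc1 | intermediate
6 | 2,4-dimethoxybenzoic acid | COc1ccc(C(=O)O)c(OC)c1 | starting material
7 | 2-(13-benzyloxy-2-oxotridecyl)-4,6-dimethoxybenzoic acid | COc1cc(OC)c(C(=O)O)c(CC(=O)CCCCCCCCCCCOCc2ccccc2)c1 | intermediate
8 | 3-(11-benzyloxyundecyl)-6,8-dimethoxyisochromen-1-one | COc1cc(OC)c2c(c1)C=C(CCCCCCCCCCCOCc3ccccc3)OC2=O | intermediate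
9 | 8-hydroxy-3-(11-hydroxyundecyl)-6-methoxyisochromen-1-one | COc1cc(O)c2c(c1)C=C(CCCCCCCCCCCO)OC2=O | intermediate
10 | 2-hydroxy-6-(13-hydroxy-2-oxotridecyl)-4-methoxybenzoic acid | COc1cc(O)c(C(=O)O)c(CC(=O)CCCCCCCCCCCO)c1 | target

## Step count and least certain steps

Total step count: 5. Longest linear sequence: 5 steps (1 → 2 → 5 → 8 → 9 → 10); compounds 3 and 6 are purchased and enter at steps 2 and 3.

**Step 3 (key step).** The most likely failure is diversion of the ylide before the catalyst can use it. The free acid can protonate 5, and the carboxylate can then displace the sulfoxide (formal O–H insertion to a 2-oxoalkyl ester). C–H metalation may also be slow, because the ortho methoxy group twists the carboxylate out of the ring plane. Protodecarboxylation of the electron-rich acid at 100 °C and incomplete dehydration of 7 are further possibilities; the latter is cured by briefly heating the crude product with TsOH in toluene. Fallback: form the other bond of the acylmethyl unit, C1'–C2', by classical enolate chemistry. The fallback sets out from ester 2. Purchased methyl 2,4-dimethoxy-6-methylbenzoate F1 is deprotonated at its benzylic methyl group with LiN(iPr)2 (THF, −78 °C; two equivalents of the anion, since the product ketone is acidic) and acylated by 2 to give methyl 2-(13-benzyloxy-2-oxotridecyl)-4,6-dimethoxybenzoate F2. Enol lactonisation with loss of methanol (TsOH, toluene, reflux) then returns to the route at 8.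

**Step 5.** Two processes may go wrong. The opening may be sluggish, because the phenoxide formed in base donates into the lactone carbonyl. On acidification the keto acid may close again or lose carbon dioxide if the acid is too strong or too warm. Fallback: unveil the acid under neutral conditions. The fallback sets out from 9: NaOCH2Ph in benzyl alcohol/THF opens the lactone by alcoholysis to benzyl 2-hydroxy-6-(13-hydroxy-2-oxotridecyl)-4-methoxybenzoate F3. Hydrogenolysis of the benzyl ester (H2, Pd/C, EtOAc, rt) then gives 10 without any contact with mineral acid.

**Step 4.** The released benzyl cation may alkylate the electron-rich ring if trapping by pentamethylbenzene is too slow. The benzyl ether of a primary alcohol may be cleaved incompletely at low temperature, and warming to force it may cost the second methyl ether. Fallback: split the two deprotections between orthogonal reagents. The fallback sets out from 8: MgI2 (Et2O/toluene, warm) removes only the chelated methyl group and gives 3-(11-benzyloxyundecyl)-8-hydroxy-6-methoxyisochromen-1-one F4. Hydrogenolysis of the benzyl ether (H2, Pd(OH)2/C, EtOAc, rt, stopped after one equivalent of hydrogen so that the C3=C4 bond of the lactone is not reduced) rejoins the route at 9.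

**Step 2.** The unactivated, enolisable benzyl ester may be acylated only slowly. The methylide may instead deprotonate the ester, which returns starting material or leads to Claisen self-condensation. Fallback: use an activated aryl ester. The fallback sets out from 2: saponification (LiOH, THF/H2O) gives 12-(benzyloxy)dodecanoic acid F5. Carbodiimide coupling with 4-nitrophenol gives 4-nitrophenyl 12-(benzyloxy)dodecanoate F6, which acylates methylide 4 at 0 °C and returns to the route at 5.

## Further compounds

F1 | step 3 | methyl 2,4-dimethoxy-6-methylbenzoate | COC(=O)c1c(C)cc(OC)cc1OC
F2 | step 3 | methyl 2-(13-benzyloxy-2-oxotridecyl)-4,6-dimethoxybenzoate | COC(=O)c1c(CC(=O)CCCCCCCCCCCOCc2ccccc2)cc(OC)cc1OC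
F3 | step 5 | benzyl 2-hydroxy-6-(13-hydroxy-2-oxotridecyl)-4-methoxybenzoate | COc1cc(O)c(C(=O)OCc2ccccc2)c(CC(=O)CCCCCCCCCCCO)c1
F4 | step 4 | 3-(11-benzyloxyundecyl)-8-hydroxy-6-methoxyisochromen-1-one | COc1cc(O)c2c(c1)C=C(CCCCCCCCCCCOCc3ccccc3)OC2=O
F5 | step 2 | 12-(benzyloxy)dodecanoic acid | OC(=O)CCCCCCCCCCCOCc1ccccc1
F6 | step 2 | 4-nitrophenyl 12-(benzyloxy)dodecanoate | O=C(Oc1ccc(cc1)[N+](=O)[O-])CCCCCCCCCCCOCc1ccccc1
A1 | alternative 1 | 2-[11-(tert-butyldiphenylsilyloxy)undecyl]-3-(3,5-dimethoxyphenyl)propanoic acid (racemic) | COc1cc(OC)cc(CC(CCCCCCCCCCCO[Si](c2ccccc2)(c2ccccc2)C(C)(C)C)C(=O)O)c1
A2 | alternative 1 | 2-[11-(tert-butyldiphenylsilyloxy)undecyl]-5,7-dimethoxyindan-1-one (racemic) | COc1cc(OC)c2c(c1)CC(CCCCCCCCCCCO[Si](c3ccccc3)(c3ccccc3)C(C)(C)C)C2=O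
A3 | alternative 2 | dimethyl 2-acetyl-3-[(2-(11-tert-butyldimethylsilyloxyundecyl)-1,3-dioxolan-2-yl)methyl]pentanedioate (mixture of diastereomers) | COC(=O)CC(CC1(CCCCCCCCCCCO[Si](C)(C)C(C)(C)C)OCCO1)C(C(C)=O)C(=O)OC
A4 | alternative 2 | methyl 2,4-dioxo-6-[(2-(11-tert-butyldimethylsilyloxyundecyl)-1,3-dioxolan-2-yl)methyl]cyclohexane-1-carboxylate (racemic) | COC(=O)C1C(=O)CC(=O)CC1CC2(CCCCCCCCCCCO[Si](C)(C)C(C)(C)C)OCCO2
A5 | alternative 3 | 2,2-dimethyl-6-{2,4-dioxo-5-[2-(11-tert-butyldimethylsilyloxyundecyl)-1,3-dioxolan-2-yl]pentyl}-1,3-dioxin-4-one | CC1(C)OC(=O)C=C(CC(=O)CC(=O)CC2(CCCCCCCCCCCO[Si](C)(C)C(C)(C)C)OCCO2)O1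
A6 | alternative 3 | 7-hydroxy-2,2-dimethyl-5-[(2-(11-tert-butyldimethylsilyloxyundecyl)-1,3-dioxolan-2-yl)methyl]benzo[d][1,3]dioxin-4-one | CC1(C)OC(=O)c2c(CC3(CCCCCCCCCCCO[Si](C)(C)C(C)(C)C)OCCO3)cc(O)cc2O1
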